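**Plan**
1. The hardest feature is the run of four contiguous stereocentres (C6, C1, C2, C3) around the fully substituted oxirane carbon C1, which carries C7. They sit in a labile vinyl oxirane in which C7–O and C3–O are benzoylated and C2–OH stays free.
2. The enabling feature is that ring C1–C6 plus exocyclic C7 is the benzoic acid skeleton. The oxygens on ipso-C1 and ortho-C2 are cis. The other two oxygens sit on C3 and C6, the termini of the diene C3=C4–C5=C6 that an ipso,ortho-dearomatisation leaves behind.
3. The retrosynthesis cuts no C–C bond. It cuts C3–OBz (C–O, with inversion) and the C7O–acyl bond, then C6–O (oxirane walked back from C1/C6 to C3/C4, alkene back to C5=C6), then C3–O/C4–O (epoxidation), and last C1–O and C2–O (back to the arene).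
4. Forward, the carbocycle is present from the start as the arene. A first oxirane is made at C3–C4 (step 2) and transposed to C1–C6 by SN2′ closure of the C1 hydroxyl (step 4). Then follow CO2Me → CH2OH → CH2OBz, desilylation and Mitsunobu benzoylation at C3.
5. The dioxygenase sets C1 and C2 in the absolute sense. C2–OH directs the epoxidation and so sets C3. The C1 oxygen, fixed on the same face, sets C6. The Mitsunobu step inverts C3 to the trans C2/C3 relation.
6. All 21 carbons of the target come from three molecules of benzoic acid.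

Key step: step 1

Assumption: pipoxide numbering (C1 = oxirane carbon bearing C7, C2 = CHOH, C3 = CHOBz, C4=C5, C6 = oxirane CH) is used for all compounds in the Why lines, and in step 1 the two hydrogens come from NADH that the living cells regenerate from fructose, so cofactor and sugar count as part of the biocatalyst system.

**Step 1**
Reactants: 1 benzoic acid
Product: 2 (1S,2R)-1,2-dihydroxycyclohexa-3,5-diene-1-carboxylic acid
Conditions: Cupriavidus necator B9 (whole cells, diol-dehydrogenase-deficient mutant), air, fructose, mineral salts, pH 7.4, 30 °C; then pH 3 (0 °C), EtOAc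
Reagents that add atoms: dioxygen, O=O
Why: Benzoate 1,2-dioxygenase, a Rieske non-haem iron enzyme, binds benzoate and O2 at its iron centre, takes two electrons from NADH and transfers both oxygen atoms suprafacially to the C1–C2 π bond, so that the arene is dearomatised in a single cis-dihydroxylation. The closest known reaction type is the whole-cell arene cis-dihydroxylation with mutants blocked in the following dehydrogenase, which is established for benzoate itself. No ring is closed, because the carbocycle of the target is the former arene ring. C1 (fully substituted, bearing C7) and C2 are set together by the chiral active site, which presents one arene face to the iron-bound oxygen and should give the (1S,2R) cis-diol, that is, the C1–O/C2–O pair of the target in its absolute configuration. The step needs ipso,ortho regioselectivity rather than the ortho,meta mode of toluene-type dioxygenases, and anchoring of the carboxylate in the binding pocket secures this. It also needs the diol to survive, which is secured by the missing diol dehydrogenase (no decarboxylative rearomatisation) and by the near-neutral medium (no acid-induced dehydration).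

**Step 2**
Reactants: 2 (1S,2R)-1,2-dihydroxycyclohexa-3,5-diene-1-carboxylic acid
Product: 3 (1S,2R,3S,6R)-2,3-dihydroxy-7-oxabicyclo[4.1.0]hept-4-ene-3-carboxylic acid (oxirane at C3–C4, cis to both hydroxyls)
Conditions: mCPBA (1.1 equiv), EtOAc, 23 °C
Reagents that add atoms: m-chloroperoxybenzoic acid, OOC(=O)c1cccc(Cl)c1
Why: Hydroxyl-directed (Henbest-type) peracid epoxidation, in which the allylic C2–OH should hydrogen-bond the peracid and deliver oxygen to C3=C4 on the face of the two hydroxyls (sets C3 and C4), while C5=C6 is deactivated by the adjacent C1 with its CO2H and OH groups and the resulting vinyl oxirane is too electron-poor for a second epoxidation.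

**Step 3**
Reactants: 3 (1S,2R,3S,6R)-2,3-dihydroxy-7-oxabicyclo[4.1.0]hept-4-ene-3-carboxylic acid
Product: 4 methyl (1S,2R,3S,6R)-2,3-dihydroxy-7-oxabicyclo[4.1.0]hept-4-ene-3-carboxylate
Conditions: TMSCHN2, toluene–MeOH (3:1), 0 → 23 °C
Reagents that add atoms: trimethylsilyldiazomethane, C[Si](C)(C)C=[N+]=[N-]
Why: Diazoalkane O-methylation of a carboxylic acid, a neutral esterification that leaves the hydroxyls, the labile vinyl oxirane and all stereocentres untouched and stops the carboxylate from attacking the oxirane.

**Step 4**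
Reactants: 4 methyl (1S,2R,3S,6R)-2,3-dihydroxy-7-oxabicyclo[4.1.0]hept-4-ene-3-carboxylate
Product: 6 methyl (1S,2R,3R,6S)-2,3-bis(triethylsilyloxy)-7-oxabicyclo[4.1.0]hept-4-ene-1-carboxylate, via methyl (1R,2R,3S,6R)-3-hydroxy-2-(triethylsilyloxy)-7-oxabicyclo[4.1.0]hept-4-ene-3-carboxylate 5 (not isolated)
Conditions: TESOTf (3 equiv), Et3N (5 equiv), CH2Cl2, −60 → 23 °C
Reagents that add atoms: triethylsilyl trifluoromethanesulfonate, CC[Si](CC)(CC)OS(=O)(=O)C(F)(F)F
Why: Silyl-triflate-induced SN2′ oxirane transposition (vinylogous Payne rearrangement), in which, after silylation of C2–OH, O-silylation of the allylic oxirane weakens C4–O and the tertiary C1–OH, held on the same face next to C6, closes the new oxirane at C6 as the double bond moves to C4=C5, so that C6 is set by the C1 stereocentre, C3 keeps its oxygen (now O-TES) and the more substituted oxirane is trapped irreversibly.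

**Step 5**
Reactants: 6 methyl (1S,2R,3R,6S)-2,3-bis(triethylsilyloxy)-7-oxabicyclo[4.1.0]hept-4-ene-1-carboxylate
Product: 7 [(1S,2R,3R,6S)-2,3-bis(triethylsilyloxy)-7-oxabicyclo[4.1.0]hept-4-en-1-yl]methanol
Conditions: DIBAL-H (2.5 equiv), CH2Cl2, −78 °C; aq. Rochelle salt
Reagents that add atoms: none
Why: Low-temperature DIBAL-H reduction of an ester to the primary alcohol, in which the glycidic ester, activated by its α-oxygen, should be reduced well before hydride can open the vinyl oxirane, the TES ethers are inert and no stereocentre is involved.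

**Step 6**
Reactants: 7 [(1S,2R,3R,6S)-2,3-bis(triethylsilyloxy)-7-oxabicyclo[4.1.0]hept-4-en-1-yl]methanol; 1 benzoic acid
Product: 8 [(1S,2R,3R,6S)-2,3-bis(triethylsilyloxy)-7-oxabicyclo[4.1.0]hept-4-en-1-yl]methyl benzoate
Conditions: 1 (1.2 equiv), DCC, DMAP (cat.), CH2Cl2, 0 → 23 °C
Reagents that add atoms: benzoic acid (1), OC(=O)c1ccccc1
Why: Steglich esterification, in which only one hydroxyl is free, the neutral carbodiimide/DMAP conditions spare oxirane and silyl ethers, and the C7–O bond is not broken, so nothing changes at C1.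

**Step 7**
Reactants: 8 [(1S,2R,3R,6S)-2,3-bis(triethylsilyloxy)-7-oxabicyclo[4.1.0]hept-4-en-1-yl]methyl benzoate
Product: 9 [(1R,2R,3R,6S)-2,3-dihydroxy-7-oxabicyclo[4.1.0]hept-4-en-1-yl]methyl benzoate (C2–OH, C3–OH and oxirane oxygen all on one face)
Conditions: TBAF/AcOH (1:1, 2.5 equiv), THF, 0 °C
Reagents that add atoms: none
Why: Fluoride-induced cleavage of silyl ethers, in which the labile TES groups should leave at 0 °C and acetic acid buffers the alkoxides, so that neither benzoyl migration (C7 → C2) nor reversal of the oxirane transposition can start.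

**Step 8**
Reactants: 9 [(1R,2R,3R,6S)-2,3-dihydroxy-7-oxabicyclo[4.1.0]hept-4-en-1-yl]methyl benzoate; 1 benzoic acid
Product: 10 (−)-pipoxide, [(1R,2R,3S,6S)-3-(benzoyloxy)-2-hydroxy-7-oxabicyclo[4.1.0]hept-4-en-1-yl]methyl benzoate
Conditions: 1 (1.3 equiv), PPh3, DIAD, toluene, −20 → 0 °C
Reagents that add atoms: benzoic acid (1), OC(=O)c1ccccc1
Why: Mitsunobu esterification with SN2 inversion, in which only the allylic C3–O-phosphonium ion can be displaced, from the open upper face, whereas C2–OH is flanked by the fully substituted C1 and shielded on that face by C7H2OBz and, being cis, cannot displace the C3 leaving group internally, so that C3 is inverted to the trans C2–OH/C3–OBz relation of the target.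

**Compound list**
1 | benzoic acid | OC(=O)c1ccccc1 | starting material
2 | (1S,2R)-1,2-dihydroxycyclohexa-3,5-diene-1-carboxylic acid | OC(=O)[C@]1(O)C=CC=C[C@H]1O | intermediate
3 | (1S,2R,3S,6R)-2,3-dihydroxy-7-oxabicyclo[4.1.0]hept-4-ene-3-carboxylic acid | OC(=O)[C@]1(O)C=C[C@H]2O[C@H]2[C@H]1O | intermediate
4 | methyl (1S,2R,3S,6R)-2,3-dihydroxy-7-oxabicyclo[4.1.0]hept-4-ene-3-carboxylate | COC(=O)[C@]1(O)C=C[C@H]2O[C@H]2[C@H]1O | intermediate
5 | methyl (1R,2R,3S,6R)-3-hydroxy-2-(triethylsilyloxy)-7-oxabicyclo[4.1.0]hept-4-ene-3-carboxylate | COC(=O)[C@]1(O)C=C[C@H]2O[C@H]2[C@H]1O[Si](CC)(CC)CC | intermediate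
6 | methyl (1S,2R,3R,6S)-2,3-bis(triethylsilyloxy)-7-oxabicyclo[4.1.0]hept-4-ene-1-carboxylate | COC(=O)[C@]12O[C@H]1C=C[C@@H](O[Si](CC)(CC)CC)[C@H]2O[Si](CC)(CC)CC | intermediate
7 | [(1S,2R,3R,6S)-2,3-bis(triethylsilyloxy)-7-oxabicyclo[4.1.0]hept-4-en-1-yl]methanol | OC[C@]12O[C@H]1C=C[C@@H](O[Si](CC)(CC)CC)[C@H]2O[Si](CC)(CC)CC | intermediate
8 | [(1S,2R,3R,6S)-2,3-bis(triethylsilyloxy)-7-oxabicyclo[4.1.0]hept-4-en-1-yl]methyl benzoate | O=C(OC[C@]12O[C@H]1C=C[C@@H](O[Si](CC)(CC)CC)[C@H]2O[Si](CC)(CC)CC)c1ccccc1 | intermediate
9 | [(1R,2R,3R,6S)-2,3-dihydroxy-7-oxabicyclo[4.1.0]hept-4-en-1-yl]methyl benzoate | O=C(OC[C@]12O[C@H]1C=C[C@@H](O)[C@H]2O)c1ccccc1 | intermediate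
10 | (−)-pipoxide, [(1R,2R,3S,6S)-3-(benzoyloxy)-2-hydroxy-7-oxabicyclo[4.1.0]hept-4-en-1-yl]methyl benzoate | O=C(OC[C@]12O[C@H]1C=C[C@H](OC(=O)c1ccccc1)[C@H]2O)c1ccccc1 | target

Total step count: 8. Longest linear sequence: 8 steps (1 → 10).

**Steps most likely to fail**

1. **Step 8.** Activation may spread over both cis hydroxyls through a cyclic dioxaphosphorane. Displacement at C3 may also be accompanied by allylic shift or by elimination. The fallback sets out from 9 and ties both oxygens into one ring electrophile in which only the allylic C3–O bond can leave. Thionyl chloride and Et3N (CH2Cl2, 0 °C) should give the 2,3-O-cyclic sulfite of 9 F1. Commercial tetrabutylammonium benzoate (DMF, 40–60 °C) should open it at C3 with inversion to the 2-O-sulfite half-ester of pipoxide F2. Mild aqueous work-up should hydrolyse F2, and the route is rejoined at 10.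

2. **Step 7.** The C7 benzoyl group may migrate to the freed C2 hydroxyl, or the oxirane may open or walk back under the fluoride conditions. The fallback sets out from 7 and removes the silyl groups before any benzoate is present (TBAF/AcOH, THF, 0 °C). This should give (1R,2R,3R,6S)-1-(hydroxymethyl)-7-oxabicyclo[4.1.0]hept-4-ene-2,3-diol F3. Both benzoates are then introduced at once by a twofold Mitsunobu reaction with 1 (2.2 equiv of 1, PPh3 and DIAD, toluene, −20 → 0 °C). C7–OH is esterified, C3–OH is inverted and the hindered C2–OH stays free. This bypasses 8 and 9 and rejoins the route at 10.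

3. **Step 5.** Hydride may be delivered to the vinyl oxirane, or the reduction of the hindered ester may stay incomplete. The fallback sets out from 2 and carries out the reduction at the diene stage, before any oxirane exists.
   - TMSCHN2 should give methyl (1S,2R)-1,2-dihydroxycyclohexa-3,5-diene-1-carboxylate F4.
   - LiAlH4 (THF, 0 °C) should give (1R,2R)-1-(hydroxymethyl)cyclohexa-3,5-diene-1,2-diol F5.
   - Selective esterification of the primary hydroxyl with 1 (DCC, DMAP, −20 °C) should give [(1R,6R)-1,6-dihydroxycyclohexa-2,4-dien-1-yl]methyl benzoate F6.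
   - Hydroxyl-directed epoxidation (mCPBA, EtOAc) should give [(1S,2R,3R,6R)-2,3-dihydroxy-7-oxabicyclo[4.1.0]hept-4-en-3-yl]methyl benzoate F7.
   - The TESOTf/Et3N transposition of step 4, applied to F7, rejoins the route at 8.

**Further compounds**
F1 | step 8 | 2,3-O-cyclic sulfite of 9 (either configuration at sulfur) | O=C(OC[C@]12O[C@H]1C=C[C@H]3OS(=O)O[C@@H]23)c1ccccc1
F2 | step 8 | 2-O-sulfite half-ester of pipoxide | O=C(OC[C@]12O[C@H]1C=C[C@H](OC(=O)c1ccccc1)[C@H]2OS(=O)O)c1ccccc1
F3 | step 7 | (1R,2R,3R,6S)-1-(hydroxymethyl)-7-oxabicyclo[4.1.0]hept-4-ene-2,3-diol | OC[C@]12O[C@H]1C=C[C@@H](O)[C@H]2O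
F4 | step 5 | methyl (1S,2R)-1,2-dihydroxycyclohexa-3,5-diene-1-carboxylate | COC(=O)[C@]1(O)C=CC=C[C@H]1O
F5 | step 5 | (1R,2R)-1-(hydroxymethyl)cyclohexa-3,5-diene-1,2-diol | OC[C@]1(O)C=CC=C[C@H]1O
F6 | step 5 | [(1R,6R)-1,6-dihydroxycyclohexa-2,4-dien-1-yl]methyl benzoate | O=C(OC[C@]1(O)C=CC=C[C@H]1O)c1ccccc1
F7 | step 5 | [(1S,2R,3R,6R)-2,3-dihydroxy-7-oxabicyclo[4.1.0]hept-4-en-3-yl]methyl benzoate | O=C(OC[C@]1(O)C=C[C@H]2O[C@H]2[C@H]1O)c1ccccc1
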